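**Retrosynthetic overview**
1. Target 15 ⇒ acid 13 by C4–C4a Friedel–Crafts acylation (pyranone ring closed last); 13 ⇐ oxidation of alcohol 11.
2. 11 ⇒ aryl C–O bond (the future O1–C8a): enantioselective Cu-catalysed mono-O-arylation of prochiral diol 9 with 10; this desymmetrisation creates the spiro quaternary stereocentre.
3. 9 ⇒ aldehyde 7 (aldol/Cannizzaro with formaldehyde) ⇒ benzocyclobutenone 5 (Wittig one-carbon homologation).
4. 5 ⇒ [2+2] of 3,4-dimethoxybenzyne (from 1) with ketene acetal 2, which places the future spiro carbon next to the OMe-bearing ring carbon.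
5. Ring order: cyclobutene (step 1), then chromanone pyranone ring (step 6); both arenes are bought.

**Notes before the steps**
- The sense of induction of the new catalyst cannot be predicted; the handedness of ligand L* is chosen by trial so that the pro-R hydroxymethyl arm of 9 is arylated.
- Numbering: bicyclo[4.2.0]octa-1,3,5-triene; C7 is the four-ring carbon bonded to aromatic C6, the methoxy groups sit on C5 (next to C6) and C4, and C8 is the ring CH2.
- Ligand for step 4 (catalyst, made separately, not a route compound): L* = N1-(5-methylbiphenyl-2-yl)-N2-[1-(naphthalen-1-yl)ethyl]oxalamide (one enantiomer, stereochemistry not shown), CC(NC(=O)C(=O)Nc1ccc(C)cc1-c1ccccc1)c1cccc2ccccc12.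
- The target stereocentre is (S). Intermediate 11 is (R) only because the CIP ranking of the two arms changes on oxidation; no bond at the stereocentre is broken after step 4.

**Step 1**
Reactants: 1 1-bromo-2,3-dimethoxybenzene; 2 1,1-dimethoxyethene
Product: 5 4,5-dimethoxybicyclo[4.2.0]octa-1,3,5-trien-7-one, via 3,4-dimethoxybenzyne 3 (not isolated), via ketone dimethyl acetal 4 (not isolated)
Conditions: NaNH2 (2.5 equiv), 2 (2 equiv), THF, 65 °C; then 1 M HCl, THF/H2O, rt
Reagents that add atoms: water, O
Why: Aryne [2+2] cycloaddition: the nucleophilic CH2 terminus of the ketene acetal adds to the aryne carbon remote from OMe, so the acetal carbon ends up next to the methoxy-bearing carbon, and acid work-up hydrolyses the acetal only after the amide base is quenched.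

**Step 2**
Reactants: 5 4,5-dimethoxybicyclo[4.2.0]octa-1,3,5-trien-7-one
Product: 7 4,5-dimethoxybicyclo[4.2.0]octa-1,3,5-triene-7-carbaldehyde (racemic), via methyl enol ether 6 (not isolated)
Conditions: Ph3P(CH2OMe)Cl (1.5 equiv), KHMDS (1.4 equiv), THF, 0 °C to rt; then 2 M HCl, THF, rt
Reagents that add atoms: (methoxymethyl)triphenylphosphonium chloride, COC[P+](c1ccccc1)(c1ccccc1)c1ccccc1.[Cl-]; water, O
Why: Wittig methoxymethylenation followed by enol-ether hydrolysis (one-carbon homologation); the salt-free ylide reacts through an oxaphosphetane without a free alkoxide, so the strained ketone should not ring-open, and the labile C7–H centre of 7 is erased in step 3.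

**Step 3**
Reactants: 7 4,5-dimethoxybicyclo[4.2.0]octa-1,3,5-triene-7-carbaldehyde
Product: 9 (4,5-dimethoxybicyclo[4.2.0]octa-1,3,5-triene-7,7-diyl)dimethanol, via hydroxymethyl aldehyde 8 (not isolated)
Conditions: 37% aq. CH2O (6 equiv), KOH (1.5 equiv), EtOH/H2O, 0 to 45 °C
Reagents that add atoms: formaldehyde, C=O
Why: Tollens condensation: crossed aldol of the single α-CH with formaldehyde, then crossed Cannizzaro reduction of the now non-enolisable aldehyde by excess formaldehyde, gives the achiral (prochiral) 1,3-diol.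

**Step 4**
Reactants: 9 (4,5-dimethoxybicyclo[4.2.0]octa-1,3,5-triene-7,7-diyl)dimethanol; 10 1-iodo-3,5-dimethoxybenzene
Product: 11 (R)-{7-[(3,5-dimethoxyphenoxy)methyl]-4,5-dimethoxybicyclo[4.2.0]octa-1,3,5-trien-7-yl}methanol
Conditions: CuI (10 mol %), L* (12 mol %, the enantiomer that gives (R)-11), Cs2CO3 (1.5 equiv), 10 (1.05 equiv), 4 Å MS, 1,4-dioxane, 40 °C
Reagents that add atoms: none
Why: Proposed new method: intermolecular enantioselective Ullmann-type etherification that desymmetrises an all-carbon-quaternary propane-1,3-diol; the anionic Cu(I)–oxalamide binds one hydroxyl as alkoxide while the second hydroxyl hydrogen-bonds to the ligand amidate oxygen, giving a rigid chelate in which the flat methoxyarene and the ring CH2 on the spiro carbon are distinguished by the chiral N-(1-naphthylethyl) arm, so that oxidative addition of ArI and C–O reductive elimination occur on the pro-R arm and set the quaternary stereocentre; closest known reactions are the Cu/chiral-diamine intramolecular desymmetrising O-arylation of 1,3-diols carrying a 2-haloaryl group and the racemic Cu/oxalamide coupling of aryl halides with primary alcohols.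

**Step 5**
Reactants: 11 (R)-{7-[(3,5-dimethoxyphenoxy)methyl]-4,5-dimethoxybicyclo[4.2.0]octa-1,3,5-trien-7-yl}methanol
Product: 13 (S)-7-[(3,5-dimethoxyphenoxy)methyl]-4,5-dimethoxybicyclo[4.2.0]octa-1,3,5-triene-7-carboxylic acid, via aldehyde 12 (not isolated)
Conditions: TPAP (10 mol %), NMO·H2O (10 equiv), MeCN, rt
Reagents that add atoms: water (from NMO·H2O), O
Why: Ley–Griffith oxidation run with NMO hydrate, which carries the primary alcohol through the aldehyde hydrate to the acid; it uses no electrophilic halogen or strong acid, so the very electron-rich trioxygenated ring should survive, and the stereocentre has no α-H.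

**Step 6**
Reactants: 13 (S)-7-[(3,5-dimethoxyphenoxy)methyl]-4,5-dimethoxybicyclo[4.2.0]octa-1,3,5-triene-7-carboxylic acid
Product: 15 (S)-4,5,5',7'-tetramethoxyspiro[bicyclo[4.2.0]octa-1,3,5-triene-7,3'-chroman]-4'-one (target), via trifluoroacetic mixed anhydride 14 (not isolated)
Conditions: TFAA (3 equiv), CH2Cl2, 0 °C to rt
Reagents that add atoms: none
Why: Intramolecular Friedel–Crafts acylation through the mixed anhydride at the position ortho to the ether oxygen and para to OMe (both ortho positions of the symmetric ring give the same 5,7-dimethoxychromanone); the quaternary centre is untouched and the mild temperature avoids benzocyclobutene ring-opening.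

**Compound list**
1 | 1-bromo-2,3-dimethoxybenzene | COc1cccc(Br)c1OC | starting material
2 | 1,1-dimethoxyethene | C=C(OC)OC | starting material
3 | 3,4-dimethoxybenzyne | COC1=C(OC)C#CC=C1 | intermediate
4 | 4,5,7,7-tetramethoxybicyclo[4.2.0]octa-1,3,5-triene | COc1ccc2CC(OC)(OC)c2c1OC | intermediate
5 | 4,5-dimethoxybicyclo[4.2.0]octa-1,3,5-trien-7-one | COc1ccc2CC(=O)c2c1OC | intermediate
6 | 4,5-dimethoxy-7-(methoxymethylidene)bicyclo[4.2.0]octa-1,3,5-triene (E/Z mixture) | COC=C1Cc2ccc(OC)c(OC)c21 | intermediate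
7 | 4,5-dimethoxybicyclo[4.2.0]octa-1,3,5-triene-7-carbaldehyde (racemic) | COc1ccc2CC(C=O)c2c1OC | intermediate
8 | 7-(hydroxymethyl)-4,5-dimethoxybicyclo[4.2.0]octa-1,3,5-triene-7-carbaldehyde (racemic) | COc1ccc2CC(CO)(C=O)c2c1OC | intermediate
9 | (4,5-dimethoxybicyclo[4.2.0]octa-1,3,5-triene-7,7-diyl)dimethanol | COc1ccc2CC(CO)(CO)c2c1OC | intermediate
10 | 1-iodo-3,5-dimethoxybenzene | COc1cc(I)cc(OC)c1 | starting material
11 | (R)-{7-[(3,5-dimethoxyphenoxy)methyl]-4,5-dimethoxybicyclo[4.2.0]octa-1,3,5-trien-7-yl}methanol | COc1cc(OC)cc(c1)OC[C@@]1(Cc3ccc(OC)c(OC)c31)CO | intermediate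
12 | (S)-7-[(3,5-dimethoxyphenoxy)methyl]-4,5-dimethoxybicyclo[4.2.0]octa-1,3,5-triene-7-carbaldehyde | COc1cc(OC)cc(c1)OC[C@@]1(Cc3ccc(OC)c(OC)c31)C=O | intermediate
13 | (S)-7-[(3,5-dimethoxyphenoxy)methyl]-4,5-dimethoxybicyclo[4.2.0]octa-1,3,5-triene-7-carboxylic acid | COc1cc(OC)cc(c1)OC[C@@]1(Cc3ccc(OC)c(OC)c31)C(=O)O | intermediate
14 | mixed anhydride of 13 with trifluoroacetic acid, (S) | COc1cc(OC)cc(c1)OC[C@@]1(Cc3ccc(OC)c(OC)c31)C(=O)OC(=O)C(F)(F)F | intermediate
15 | (S)-4,5,5',7'-tetramethoxyspiro[bicyclo[4.2.0]octa-1,3,5-triene-7,3'-chroman]-4'-one | COc1cc(OC)c2c(c1)OC[C@@]1(Cc3ccc(OC)c(OC)c31)C2=O | target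

**Totals**
Total steps: 6. Longest linear sequence: 6.

**Steps most likely to fail**

Step 4 (the proposed desymmetrising O-arylation; enantioselectivity or mono/bis selectivity may be poor). The fallback sets out from 9 and comes back at 13, using resolution instead of asymmetric catalysis. Diol 9 (2 equiv, excess recovered) is mono-arylated with 10 under ordinary Ullmann conditions (CuI, 3,4,7,8-tetramethyl-1,10-phenanthroline, Cs2CO3, toluene, 90 °C) to give racemic {7-[(3,5-dimethoxyphenoxy)methyl]-4,5-dimethoxybicyclo[4.2.0]octa-1,3,5-trien-7-yl}methanol F1. Oxidation as in step 5 gives racemic 7-[(3,5-dimethoxyphenoxy)methyl]-4,5-dimethoxybicyclo[4.2.0]octa-1,3,5-triene-7-carboxylic acid F2. Fractional crystallisation with 1-phenylethylamine (of the handedness that forms the less soluble salt with the (S)-acid) from EtOH/EtOAc gives the 1-phenylethylammonium (S)-carboxylate salt F3, and 1 M HCl liberates 13. The same salt crystallisation can also raise the ee of 13 from the main route.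

Step 2 (nucleophilic ylide on a strained, ring-opening-prone ketone). The fallback sets out from 5 and comes back at 7, replacing the basic ylide by a titanium carbene followed by anti-Markovnikov hydration. Tebbe reagent (THF, −40 to 0 °C) gives 4,5-dimethoxy-7-methylidenebicyclo[4.2.0]octa-1,3,5-triene F4. BH3·THF at 0 °C gives tris[(4,5-dimethoxybicyclo[4.2.0]octa-1,3,5-trien-7-yl)methyl]borane F5, which is oxidised in the same flask (NaOH, H2O2) to (4,5-dimethoxybicyclo[4.2.0]octa-1,3,5-trien-7-yl)methanol F6. Parikh–Doering oxidation (SO3·pyridine, DMSO, iPr2NEt, CH2Cl2, 0 °C) then gives 7.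

Step 5 (four-electron oxidation next to a phloroglucinol-type ring that is easily attacked by oxidants). The fallback sets out from 11 and comes back at 15, closing the ring at the aldehyde level and so bypassing 13 and step 6. Parikh–Doering oxidation of 11 gives aldehyde 12, now isolated. BF3·OEt2 (CH2Cl2, −20 °C) effects intramolecular Friedel–Crafts hydroxyalkylation to (S)-4'-hydroxy-4,5,5',7'-tetramethoxyspiro[bicyclo[4.2.0]octa-1,3,5-triene-7,3'-chromane] F7 (both C4' epimers). MnO2 (CH2Cl2, rt) oxidises this benzylic alcohol to 15.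

**Further compounds**
F1 | step 4 | racemic {7-[(3,5-dimethoxyphenoxy)methyl]-4,5-dimethoxybicyclo[4.2.0]octa-1,3,5-trien-7-yl}methanol | COc1cc(OC)cc(OCC2(CO)Cc3ccc(OC)c(OC)c32)c1
F2 | step 4 | racemic 7-[(3,5-dimethoxyphenoxy)methyl]-4,5-dimethoxybicyclo[4.2.0]octa-1,3,5-triene-7-carboxylic acid | COc1cc(OC)cc(OCC2(C(=O)O)Cc3ccc(OC)c(OC)c32)c1
F3 | step 4 | 1-phenylethylammonium (S)-7-[(3,5-dimethoxyphenoxy)methyl]-4,5-dimethoxybicyclo[4.2.0]octa-1,3,5-triene-7-carboxylate (amine stereochemistry not shown) | COc1cc(OC)cc(c1)OC[C@@]1(Cc3ccc(OC)c(OC)c31)C(=O)[O-].CC([NH3+])c1ccccc1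
F4 | step 2 | 4,5-dimethoxy-7-methylidenebicyclo[4.2.0]octa-1,3,5-triene | C=C1Cc2ccc(OC)c(OC)c21
F5 | step 2 | tris[(4,5-dimethoxybicyclo[4.2.0]octa-1,3,5-trien-7-yl)methyl]borane | B(CC1Cc2ccc(OC)c(OC)c21)(CC1Cc2ccc(OC)c(OC)c21)CC1Cc2ccc(OC)c(OC)c21
F6 | step 2 | (4,5-dimethoxybicyclo[4.2.0]octa-1,3,5-trien-7-yl)methanol (racemic) | OCC1Cc2ccc(OC)c(OC)c21
F7 | step 5 | (S)-4'-hydroxy-4,5,5',7'-tetramethoxyspiro[bicyclo[4.2.0]octa-1,3,5-triene-7,3'-chromane] (C4' epimers) | COc1cc(OC)c2c(c1)OC[C@@]1(Cc3ccc(OC)c(OC)c31)C2O
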